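**Retrosynthetic overview**
1. The B-ring silyl ether is removed last (12 → 13). Before that, the 8-prenyl group and the free 5-OH arise together from the 5-O-prenyl ether 11 by a Eu(III)-catalysed para-Claisen (Claisen–Cope) shift, so the prenyl ether also protects the peri-hydroxyl during the key step.
2. Key disconnection C2–C1′ (with C3–OH): 11 ⇒ flat, achiral chromone 4 + arylzinc 8. A Rh/BINAP-catalysed asymmetric conjugate arylation gives the (2S)-enol silane, and Rubottom oxidation in the same operation sets C3 anti to the aryl group.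
3. Enabling feature: in ring C the atoms O1–C2=C3–C4=O form a vinylogous ester. C2 is the β-carbon of an enone and accepts the aryl group; C3 is the α-carbon and emerges as an O4-silyl enolate ready for oxygenation, with the new C2 aryl group as its only control element.
4. Chromone 4 ⇒ 2′,6′-dihydroxy-4′-methoxyacetophenone 1 (mono-O-prenylation, DMF-DMA, cyclisation); aryl donor ⇒ 5-bromo-2-methoxyphenol 5.
5. Ring order: rings A and B are bought aromatic; ring C (pyranone) is closed in step 2 and brought to its final oxidation level and configuration in step 4.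

Key step: step 4

Assumption: 1 is taken as a catalogue compound (otherwise one 4-O-methylation from phloroacetophenone), and the BINAP enantiomer in step 4 is the one that gives 2S in 9, expected to be (S)-BINAP by analogy with N-acyl-4-quinolones and to be confirmed on the first run.

**Route**

Step 1
Reactants: 1 1-(2,6-dihydroxy-4-methoxyphenyl)ethan-1-one
Product: 2 1-[2-hydroxy-4-methoxy-6-(3-methylbut-2-enyloxy)phenyl]ethan-1-one
Conditions: prenyl bromide (1.05 equiv), K2CO3, acetone, reflux
Reagents that add atoms: prenyl bromide (1-bromo-3-methylbut-2-ene), CC(C)=CCBr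
Why: Williamson O-alkylation; the two hydroxyls are equivalent, and after the first alkylation the remaining one is held in the hydrogen bond to the ketone, so mono-etherification should prevail.

Step 2
Reactants: 2 1-[2-hydroxy-4-methoxy-6-(3-methylbut-2-enyloxy)phenyl]ethan-1-one
Product: 4 7-methoxy-5-(3-methylbut-2-enyloxy)-4H-chromen-4-one, via enaminone 3 (not isolated)
Conditions: Me2NCH(OMe)2, PhMe, 90 °C; then AcOH, CH2Cl2, 40 °C
Reagents that add atoms: N,N-dimethylformamide dimethyl acetal, COC(OC)N(C)C
Why: Enaminone condensation of the methyl ketone, then acid-promoted 6-endo oxa-Michael addition of the phenol and loss of dimethylamine (addition–elimination) closes the pyranone ring; acetic acid should be too weak to ionise the prenyl aryl ether.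

Step 3
Reactants: 5 5-bromo-2-methoxyphenol
Product: 6 (5-bromo-2-methoxyphenoxy)tri(propan-2-yl)silane
Conditions: TIPSCl, imidazole, DMF, rt
Reagents that add atoms: chlorotri(propan-2-yl)silane (TIPSCl), CC(C)[Si](Cl)(C(C)C)C(C)C
Why: Standard O-silylation of a phenol; the bulky aryl silyl ether should tolerate halogen–lithium exchange, the organozinc, DMDO and mild acid, and it is meta to the metalated carbon, so no silyl migration is expected.

Step 4
Reactants: 4 7-methoxy-5-(3-methylbut-2-enyloxy)-4H-chromen-4-one; 6 (5-bromo-2-methoxyphenoxy)tri(propan-2-yl)silane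
Product: 11 (2R,3R)-3-hydroxy-7-methoxy-2-[4-methoxy-3-(triisopropylsilyloxy)phenyl]-5-(3-methylbut-2-enyloxy)chroman-4-one, via aryllithium 7 (not isolated), via arylzinc chloride 8 (not isolated), via enol silane 9 (not isolated), via silyloxy epoxide 10 (not isolated)
Conditions: 6 (2 equiv), n-BuLi, THF, −78 °C; ZnCl2, → rt; 4, [RhCl((S)-BINAP)]2 (2.5 mol%), TMSCl (2 equiv), THF, 20 °C; pentane/Et3N, cold aq NaHCO3 wash, concentrate; DMDO (1.05 equiv), acetone/CH2Cl2, −78 °C; 10% aq citric acid, THF, 0 °C
Reagents that add atoms: dimethyldioxirane, CC1(C)OO1 (the C3 oxygen of 11); in the intermediates only: n-butyllithium, [Li]CCCC (Li of 7); zinc chloride, Cl[Zn]Cl (ZnCl of 8); chlorotrimethylsilane, C[Si](C)(C)Cl (Me3Si of 9 and 10)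
Why: Proposed new method: transmetalation of 8 to Rh(I)/BINAP gives an aryl–rhodium species that inserts the C2=C3 bond of 4 with the aryl group going to C2, the oxa-π-allyl rhodium enolate is silylated on O4 by TMSCl to release enol silane 9, and the C3=C4 bond of 9 is then epoxidised by dimethyldioxirane (Rubottom oxidation) and the silyloxy oxirane 10 hydrolysed to the α-hydroxy ketone. The closest known reaction types are the Rh/BINAP-catalysed asymmetric 1,4-addition of arylzinc chlorides with TMSCl to N-acyl-4-quinolones and 2,3-dihydro-4-pyridones, the Rh- and Pd-catalysed asymmetric 1,4-additions of arylboronic acids to chromones, and the DMDO oxidation of flavanone silyl enol ethers to trans-3-hydroxyflavanones; new here are the arylzinc/TMSCl variant on a chromone and its direct coupling to the oxidation. No ring of the target is closed: only the transient oxirane of 10 forms (3-exo epoxidation) and is opened again. C2 is set by the chiral ligand (enantioface selection in the carborhodation), and C3 by the C2 aryl group, which shields one face of the enol silane so that oxygen arrives anti and the 2,3-trans (diequatorial, also thermodynamically favoured) product should result. The step needs 1,4- over 1,2-addition, which the arylrhodium/arylzinc pair secures because neither adds to the ketone, and oxidation of the enol silane in preference to the prenyl ether alkene, which the far higher nucleophilicity of the electron-rich silyl enol ether toward one equivalent of DMDO at −78 °C should secure. Because the addition delivers the enol silane directly, no base-mediated enolisation, which would open the pyranone ring by β-elimination of the phenoxide and racemise C2, is needed.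

Step 5
Reactants: 11 (2R,3R)-3-hydroxy-7-methoxy-2-[4-methoxy-3-(triisopropylsilyloxy)phenyl]-5-(3-methylbut-2-enyloxy)chroman-4-one
Product: 12 (2R,3R)-3,5-dihydroxy-7-methoxy-2-[4-methoxy-3-(triisopropylsilyloxy)phenyl]-8-(3-methylbut-2-enyl)chroman-4-one
Conditions: Eu(fod)3 (10 mol%), NaHCO3, PhCl, 85 °C
Reagents that add atoms: none
Why: Lewis-acid-catalysed aromatic para-Claisen (Claisen–Cope) rearrangement: Eu(III) chelated between O4 and O5 promotes the [3,3] shift of the prenyl group to C6 (the only free ortho position), a second [3,3] (Cope) shift carries it to C8 with the normal prenyl connectivity, and tautomerisation gives the chelated 5-phenol; no stereocentre is touched and no base is present.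

Step 6
Reactants: 12 (2R,3R)-3,5-dihydroxy-7-methoxy-2-[4-methoxy-3-(triisopropylsilyloxy)phenyl]-8-(3-methylbut-2-enyl)chroman-4-one
Product: 13 (2R,3R)-3,5-dihydroxy-2-(3-hydroxy-4-methoxyphenyl)-7-methoxy-8-(3-methylbut-2-enyl)chroman-4-one
Conditions: TBAF, AcOH (1:1), THF, 0 °C
Reagents that add atoms: none
Why: Fluoride cleavage of the aryl silyl ether; buffering with acetic acid keeps the medium non-basic, so neither retro-oxa-Michael opening at C2 nor enolisation at C3 should occur, and the prenyl group is inert.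

**Compound list**
1 | 1-(2,6-dihydroxy-4-methoxyphenyl)ethan-1-one | CC(=O)c1c(O)cc(OC)cc1O | starting material
2 | 1-[2-hydroxy-4-methoxy-6-(3-methylbut-2-enyloxy)phenyl]ethan-1-one | CC(=O)c1c(O)cc(OC)cc1OCC=C(C)C | intermediate
3 | (E)-3-(dimethylamino)-1-[2-hydroxy-4-methoxy-6-(3-methylbut-2-enyloxy)phenyl]prop-2-en-1-one | CN(C)/C=C/C(=O)c1c(O)cc(OC)cc1OCC=C(C)C | intermediate
4 | 7-methoxy-5-(3-methylbut-2-enyloxy)-4H-chromen-4-one | COc1cc(OCC=C(C)C)c2C(=O)C=COc2c1 | intermediate
5 | 5-bromo-2-methoxyphenol | COc1ccc(Br)cc1O | starting material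
6 | (5-bromo-2-methoxyphenoxy)tri(propan-2-yl)silane | COc1ccc(Br)cc1O[Si](C(C)C)(C(C)C)C(C)C | intermediate
7 | [4-methoxy-3-(triisopropylsilyloxy)phenyl]lithium | COc1ccc([Li])cc1O[Si](C(C)C)(C(C)C)C(C)C | intermediate
8 | [4-methoxy-3-(triisopropylsilyloxy)phenyl]zinc chloride | COc1ccc([Zn]Cl)cc1O[Si](C(C)C)(C(C)C)C(C)C | intermediate
9 | (2S)-7-methoxy-2-[4-methoxy-3-(triisopropylsilyloxy)phenyl]-5-(3-methylbut-2-enyloxy)-4-(trimethylsilyloxy)-2H-chromene | COc1ccc([C@H]2Oc3cc(OC)cc(OCC=C(C)C)c3C(O[Si](C)(C)C)=C2)cc1O[Si](C(C)C)(C(C)C)C(C)C | intermediate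
10 | (2R,3R,4R)-3,4-epoxy-7-methoxy-2-[4-methoxy-3-(triisopropylsilyloxy)phenyl]-5-(3-methylbut-2-enyloxy)-4-(trimethylsilyloxy)chromane (oxirane oxygen anti to the 2-aryl group) | COc1ccc([C@H]2Oc3cc(OC)cc(OCC=C(C)C)c3[C@]4(O[Si](C)(C)C)O[C@H]24)cc1O[Si](C(C)C)(C(C)C)C(C)C | intermediate
11 | (2R,3R)-3-hydroxy-7-methoxy-2-[4-methoxy-3-(triisopropylsilyloxy)phenyl]-5-(3-methylbut-2-enyloxy)chroman-4-one (2,3-trans) | COc1ccc([C@H]2Oc3cc(OC)cc(OCC=C(C)C)c3C(=O)[C@@H]2O)cc1O[Si](C(C)C)(C(C)C)C(C)C | intermediate
12 | (2R,3R)-3,5-dihydroxy-7-methoxy-2-[4-methoxy-3-(triisopropylsilyloxy)phenyl]-8-(3-methylbut-2-enyl)chroman-4-one | COc1ccc([C@H]2Oc3c(CC=C(C)C)c(OC)cc(O)c3C(=O)[C@@H]2O)cc1O[Si](C(C)C)(C(C)C)C(C)C | intermediate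
13 | (2R,3R)-3,5-dihydroxy-2-(3-hydroxy-4-methoxyphenyl)-7-methoxy-8-(3-methylbut-2-enyl)chroman-4-one | COc1ccc([C@H]2Oc3c(CC=C(C)C)c(OC)cc(O)c3C(=O)[C@@H]2O)cc1O | target

**Step count and risks**
Total steps: 6. Longest linear sequence: 5 steps (steps 1, 2, 4, 5, 6 from 1); the B-ring branch is steps 3, 4, 5, 6.

Steps most likely to fail:

1. Step 4 (Proposed new method). Aryl transfer to the electron-rich 5,7-dioxygenated chromone may be slow, enantioface discrimination may be poor, the TMS enol ether may hydrolyse during the work-up between the two stages, or the oxidant may also attack the prenyl ether double bond. The fallback uses known chemistry and sets out from 6 and 4. Bromide 6 is lithiated to 7 and quenched with B(OiPr)3, then aqueous HCl, to give [4-methoxy-3-(triisopropylsilyloxy)phenyl]boronic acid F1. Rh(I)/chiral-diene-catalysed asymmetric 1,4-addition of F1 to 4 in toluene/water should give the isolable flavanone (2S)-7-methoxy-2-[4-methoxy-3-(triisopropylsilyloxy)phenyl]-5-(3-methylbut-2-enyloxy)chroman-4-one F2. Soft enolisation of F2 (TMSOTf, Et3N, CH2Cl2, 0 °C; no strong base, so C2 is not exposed to ring opening) gives enol silane 9, where the route is rejoined (DMDO, then citric acid, to 11).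

2. Step 5. The C6 dienone intermediate may enolise to the 6-(1,1-dimethylallyl) isomer instead of undergoing the Cope shift, the prenyl group may be lost by ionisation, or the α-hydroxy ketone may epimerise under Lewis-acidic heating. The fallback moves the rearrangement ahead of the key step and sets out from 4. Eu(fod)3 in PhCl at 85 °C should give 5-hydroxy-7-methoxy-8-(3-methylbut-2-enyl)-4H-chromen-4-one F3, with regioisomers removed at this cheap, achiral stage. TBSOTf/2,6-lutidine gives 5-(tert-butyldimethylsilyloxy)-7-methoxy-8-(3-methylbut-2-enyl)-4H-chromen-4-one F4. The step 4 sequence with 8 then leads through the (2S)-enol silane F5 and the (2R,3R,4R)-silyloxy epoxide F6 to (2R,3R)-5-(tert-butyldimethylsilyloxy)-3-hydroxy-7-methoxy-2-[4-methoxy-3-(triisopropylsilyloxy)phenyl]-8-(3-methylbut-2-enyl)chroman-4-one F7. TBAF/AcOH removes both silyl ethers and returns to the route at 13.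

3. Step 2. The acid-labile prenyl aryl ether may be cleaved, or the phenol O-methylated by the formamide acetal, during enaminone formation and ring closure. The fallback inverts the order of ring closure and etherification and sets out from 1. DMF-DMA gives (E)-1-(2,6-dihydroxy-4-methoxyphenyl)-3-(dimethylamino)prop-2-en-1-one F8, and HCl in CH2Cl2 closes it to 5-hydroxy-7-methoxy-4H-chromen-4-one F9. Mitsunobu etherification of the single remaining hydroxyl with 3-methylbut-2-en-1-ol (PPh3, DIAD, THF) returns to the route at 4.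

**Further compounds**
F1 | step 4 | [4-methoxy-3-(triisopropylsilyloxy)phenyl]boronic acid | COc1ccc(B(O)O)cc1O[Si](C(C)C)(C(C)C)C(C)C
F2 | step 4 | (2S)-7-methoxy-2-[4-methoxy-3-(triisopropylsilyloxy)phenyl]-5-(3-methylbut-2-enyloxy)chroman-4-one | COc1ccc([C@H]2Oc3cc(OC)cc(OCC=C(C)C)c3C(=O)C2)cc1O[Si](C(C)C)(C(C)C)C(C)C
F3 | step 5 | 5-hydroxy-7-methoxy-8-(3-methylbut-2-enyl)-4H-chromen-4-one | COc1cc(O)c2C(=O)C=COc2c1CC=C(C)C
F4 | step 5 | 5-(tert-butyldimethylsilyloxy)-7-methoxy-8-(3-methylbut-2-enyl)-4H-chromen-4-one | COc1cc(O[Si](C)(C)C(C)(C)C)c2C(=O)C=COc2c1CC=C(C)C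
F5 | step 5 | (2S)-5-(tert-butyldimethylsilyloxy)-7-methoxy-2-[4-methoxy-3-(triisopropylsilyloxy)phenyl]-8-(3-methylbut-2-enyl)-4-(trimethylsilyloxy)-2H-chromene | COc1ccc([C@H]2Oc3c(CC=C(C)C)c(OC)cc(O[Si](C)(C)C(C)(C)C)c3C(O[Si](C)(C)C)=C2)cc1O[Si](C(C)C)(C(C)C)C(C)C
F6 | step 5 | (2R,3R,4R)-5-(tert-butyldimethylsilyloxy)-3,4-epoxy-7-methoxy-2-[4-methoxy-3-(triisopropylsilyloxy)phenyl]-8-(3-methylbut-2-enyl)-4-(trimethylsilyloxy)chromane | COc1ccc([C@H]2Oc3c(CC=C(C)C)c(OC)cc(O[Si](C)(C)C(C)(C)C)c3[C@]4(O[Si](C)(C)C)O[C@H]24)cc1O[Si](C(C)C)(C(C)C)C(C)C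
F7 | step 5 | (2R,3R)-5-(tert-butyldimethylsilyloxy)-3-hydroxy-7-methoxy-2-[4-methoxy-3-(triisopropylsilyloxy)phenyl]-8-(3-methylbut-2-enyl)chroman-4-one | COc1ccc([C@H]2Oc3c(CC=C(C)C)c(OC)cc(O[Si](C)(C)C(C)(C)C)c3C(=O)[C@@H]2O)cc1O[Si](C(C)C)(C(C)C)C(C)C
F8 | step 2 | (E)-1-(2,6-dihydroxy-4-methoxyphenyl)-3-(dimethylamino)prop-2-en-1-one | CN(C)/C=C/C(=O)c1c(O)cc(OC)cc1O
F9 | step 2 | 5-hydroxy-7-methoxy-4H-chromen-4-one | COc1cc(O)c2C(=O)C=COc2c1
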